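**Retrosynthetic overview**
- Target 19 ← bromide-for-silyloxy exchange with inversion at the side-chain carbon ← Mitsunobu acetate inversion at the ring carbinol ← allylic alcohol 16.
- 16 ← ring expansion of bicyclo[3.1.0]hexane 14: loss of the endo C6 bromide with opening of the C1–C5 bond gives a cyclohexenyl cation, captured by water.
- 14 ← exo-chloroacetylation of the lithium carbenoid from tribromide 8, CBS reduction, silylation; 8 ← dibromocarbene + (S)-4-bromo-3,3-dimethylcyclopentene 6.
- 6 ← 2,2-dimethylcyclopentane-1,3-dione 1 by CBS desymmetrization, triflate-to-bromide inversion, enol triflate formation and reduction.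
- Ring order: cyclopentane (in 1) → fused cyclopropane (step 5) → cyclohexene by one-carbon expansion (step 9). Enabling feature: in 14 the cyclopropane C1–C5–C6 is cis-fused to the cyclopentane C1–C2–C3–C4–C5, and C6 carries an endo bromide plus the exo side chain, so cleavage of the shared C1–C5 bond gives the allyl cation C1–C6–C5.

Key step: step 9

Assumption: both CBS reductions follow the usual large/small model; if either sense proved opposite, the enantiomeric catalyst would be used. Dibromocarbene is drawn adding anti to the C–Br bond; the syn adduct would converge, because both ring-fusion carbons become trigonal in step 9.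

**Step 1**
Reactants: 1 2,2-dimethylcyclopentane-1,3-dione
Product: 2 (R)-3-hydroxy-2,2-dimethylcyclopentan-1-one
Conditions: (S)-Me-CBS oxazaborolidine [(S)-1-methyl-3,3-diphenyltetrahydro-1H,3H-pyrrolo[1,2-c][1,3,2]oxazaborole, C18H20BNO] (10 mol %), BH3·SMe2 (0.6 equiv), THF, −30 °C; MeOH
Reagents that add atoms: none
Why: Corey–Bakshi–Shibata reduction distinguishes the two enantiotopic faces of either carbonyl, and with the quaternary carbon as the large flank and CH2 as the small flank the (S)-catalyst should give the R carbinol.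

**Step 2**
Reactants: 2 (R)-3-hydroxy-2,2-dimethylcyclopentan-1-one
Product: 4 (S)-3-bromo-2,2-dimethylcyclopentan-1-one, via secondary triflate 3 (not isolated)
Conditions: Tf2O, 2,6-lutidine, CH2Cl2, −40 °C; then Bu4NBr, −40 → 0 °C
Reagents that add atoms: tetrabutylammonium bromide, CCCC[N+](CCCC)(CCCC)CCCC.[Br-]
Why: SN2 displacement of the triflate by bromide with inversion (R carbinol to S bromide) should be feasible because the neighbouring carbonyl retards ionization and methyl shift and the five-membered ring leaves the backside open, as in inversions at steroid ring D carbinols next to a quaternary carbon.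

**Step 3**
Reactants: 4 (S)-3-bromo-2,2-dimethylcyclopentan-1-one
Product: 5 (4S)-4-bromo-5,5-dimethylcyclopent-1-en-1-yl trifluoromethanesulfonate
Conditions: Tf2O, 2,6-di-tert-butyl-4-methylpyridine, CH2Cl2, 0 °C → rt
Reagents that add atoms: triflic anhydride, O=S(=O)(OS(=O)(=O)C(F)(F)F)C(F)(F)F
Why: O-triflation of the only possible enol (the other α-carbon is quaternary) gives one enol triflate regioisomer under non-nucleophilic, weakly basic conditions that leave the C–Br stereocenter untouched.

**Step 4**
Reactants: 5 (4S)-4-bromo-5,5-dimethylcyclopent-1-en-1-yl trifluoromethanesulfonate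
Product: 6 (S)-4-bromo-3,3-dimethylcyclopent-1-ene
Conditions: Pd(OAc)2 (5 mol %), PPh3, HCO2H, Bu3N, DMF, 60 °C
Reagents that add atoms: none
Why: Palladium-catalysed formate reduction of an enol triflate gives the alkene, and the hindered secondary alkyl bromide should not add to zerovalent palladium under these conditions.

**Step 5**
Reactants: 6 (S)-4-bromo-3,3-dimethylcyclopent-1-ene; 7 bromoform
Product: 8 (1S,3S,5S)-3,6,6-tribromo-2,2-dimethylbicyclo[3.1.0]hexane
Conditions: KOtBu, pentane, −20 → 0 °C
Reagents that add atoms: bromoform, BrC(Br)Br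
Why: [2+1] addition of dibromocarbene to the cis-alkene gives the cis-fused gem-dibromocyclopropane, expected mainly anti to the C–Br bond; low temperature and the insoluble base limit E2 loss of HBr.

**Step 6**
Reactants: 8 (1S,3S,5S)-3,6,6-tribromo-2,2-dimethylbicyclo[3.1.0]hexane; 9 2-chloro-N-methoxy-N-methylacetamide
Product: 12 1-[(1S,3S,5S,6S)-3,6-dibromo-2,2-dimethylbicyclo[3.1.0]hexan-6-yl]-2-chloroethan-1-one, via exo-lithio carbenoid 10 (not isolated), via tetrahedral lithium adduct 11 (not isolated)
Conditions: 8 added to n-BuLi (1.05 equiv), THF–Et2O–pentane, −105 °C; then 9, −105 → −78 °C; aq. NH4Cl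
Reagents that add atoms: 2-chloro-N-methoxy-N-methylacetamide, CN(OC)C(=O)CCl
Why: Bromine–lithium exchange takes the less hindered exo bromine, inverse addition keeps unreacted 8 from equilibrating the carbenoid, and Weinreb acylation with retention places the acyl group exo and leaves the endo bromide needed in step 9; the secondary alkyl bromide should not exchange at this temperature.

**Step 7**
Reactants: 12 1-[(1S,3S,5S,6S)-3,6-dibromo-2,2-dimethylbicyclo[3.1.0]hexan-6-yl]-2-chloroethan-1-one
Product: 13 (1S)-1-[(1S,3S,5S,6S)-3,6-dibromo-2,2-dimethylbicyclo[3.1.0]hexan-6-yl]-2-chloroethan-1-ol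
Conditions: (R)-Me-CBS oxazaborolidine (C18H20BNO, 20 mol %), BH3·SMe2, THF, −20 °C; MeOH
Reagents that add atoms: none
Why: CBS reduction with the bicyclic 1-bromocyclopropyl group as large and CH2Cl as small substituent should give, with the (R)-catalyst, the carbinol whose later invertive bromination gives the S bromide.

**Step 8**
Reactants: 13 (1S)-1-[(1S,3S,5S,6S)-3,6-dibromo-2,2-dimethylbicyclo[3.1.0]hexan-6-yl]-2-chloroethan-1-ol
Product: 14 tert-butyl{(1S)-1-[(1S,3S,5S,6S)-3,6-dibromo-2,2-dimethylbicyclo[3.1.0]hexan-6-yl]-2-chloroethoxy}dimethylsilane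
Conditions: TBSOTf, 2,6-lutidine, CH2Cl2, −78 → 0 °C
Reagents that add atoms: tert-butyldimethylsilyl triflate, CC(C)(C)[Si](C)(C)OS(=O)(=O)C(F)(F)F
Why: Silyl triflate silylation of the hindered secondary alcohol leaves only one free hydroxyl for steps 9 and 10 and installs the group later exchanged directly for bromide.

**Step 9**
Reactants: 14 tert-butyl{(1S)-1-[(1S,3S,5S,6S)-3,6-dibromo-2,2-dimethylbicyclo[3.1.0]hexan-6-yl]-2-chloroethoxy}dimethylsilane
Product: 16 (1S,5S)-5-bromo-2-[(1R)-1-(tert-butyldimethylsilyloxy)-2-chloroethyl]-4,4-dimethylcyclohex-2-en-1-ol, via cyclohexenyl cation 15 (not isolated)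
Conditions: AgNO3 (1.5 equiv), CaCO3, acetone–H2O (4:1), 20–40 °C, dark
Reagents that add atoms: water, O
Why: Silver-assisted ionization of the endo C6–Br bond is concerted with the Woodward–Hoffmann-allowed disrotatory opening of the cyclopropane (cleavage of the C1–C5 bond shared by both rings), which turns the five-membered ring into the 2-substituted cyclohex-2-enyl cation 15 that water then captures; the closest known reaction type is the silver-promoted solvolytic ring expansion of ring-fused gem-dihalo- and monohalocyclopropanes to 2-substituted cyclohex-2-enyl alcohols and esters. No ring is closed: the six-membered ring arises by two-electron electrocyclic opening of the three-membered ring, which inserts C6 between the two former alkene carbons. The new carbinol stereocenter is set by attack of water anti to the ring bromide, which should sit pseudoaxial in the cation (one gauche contact fewer with the gem-dimethyl group and no 1,3-diaxial partner), giving the 1,5-trans alcohol, and the CH2Cl group of the side chain should lie on the bromine face when its C–H is in the allyl plane. Regioselectivity for the terminus remote from the quaternary carbon is secured because the other terminus is neopentylic. Chemoselectivity among the three carbon–halogen bonds is secured by strain release at the tertiary endo cyclopropyl bromide, whereas the secondary ring bromide and the primary chloride ionize far more slowly, and CaCO3 keeps the silyl ether intact.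

**Step 10**
Reactants: 16 (1S,5S)-5-bromo-2-[(1R)-1-(tert-butyldimethylsilyloxy)-2-chloroethyl]-4,4-dimethylcyclohex-2-en-1-ol; 17 acetic acid
Product: 18 (1R,5S)-5-bromo-2-[(1R)-1-(tert-butyldimethylsilyloxy)-2-chloroethyl]-4,4-dimethylcyclohex-2-en-1-yl acetate
Conditions: PPh3, DIAD, THF, 0 °C → rt
Reagents that add atoms: acetic acid, CC(=O)O
Why: Mitsunobu esterification displaces the activated hydroxyl by acetate in an SN2 sense with inversion, converting the trans alcohol into the cis acetate, while SN2' attack at the other allyl terminus is blocked by the gem-dimethyl group.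

**Step 11**
Reactants: 18 (1R,5S)-5-bromo-2-[(1R)-1-(tert-butyldimethylsilyloxy)-2-chloroethyl]-4,4-dimethylcyclohex-2-en-1-yl acetate
Product: 19 (1R,5S)-5-bromo-2-[(1S)-1-bromo-2-chloroethyl]-4,4-dimethylcyclohex-2-en-1-yl acetate
Conditions: Ph3PBr2 (1.3 equiv), CH2Cl2, 0 °C → rt
Reagents that add atoms: triphenylphosphine dibromide, Br[P+](c1ccccc1)(c1ccccc1)c1ccccc1.[Br-]
Why: Triphenylphosphine dibromide converts the silyl ether directly into the bromide by silyl–bromine exchange and SN2 displacement at carbon with inversion (R silyl ether to S bromide); the β-chlorine disfavours ionization and SN2' attack would have to occur at the neopentylic ring carbon.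

**Compound list**
1 | 2,2-dimethylcyclopentane-1,3-dione | CC1(C)C(=O)CCC1=O | starting material
2 | (R)-3-hydroxy-2,2-dimethylcyclopentan-1-one | CC1(C)C(=O)CC[C@H]1O | intermediate
3 | (R)-2,2-dimethyl-3-oxocyclopentyl trifluoromethanesulfonate (not isolated) | CC1(C)C(=O)CC[C@H]1OS(=O)(=O)C(F)(F)F | intermediate
4 | (S)-3-bromo-2,2-dimethylcyclopentan-1-one | CC1(C)C(=O)CC[C@@H]1Br | intermediate
5 | (4S)-4-bromo-5,5-dimethylcyclopent-1-en-1-yl trifluoromethanesulfonate | CC1(C)C(OS(=O)(=O)C(F)(F)F)=CC[C@@H]1Br | intermediate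
6 | (S)-4-bromo-3,3-dimethylcyclopent-1-ene | CC1(C)C=CC[C@@H]1Br | intermediate
7 | bromoform | BrC(Br)Br | starting material
8 | (1S,3S,5S)-3,6,6-tribromo-2,2-dimethylbicyclo[3.1.0]hexane | CC1(C)[C@@H]2[C@@H](C2(Br)Br)C[C@@H]1Br | intermediate
9 | 2-chloro-N-methoxy-N-methylacetamide | CN(OC)C(=O)CCl | starting material
10 | (1S,3S,5S)-3,6-endo-dibromo-6-exo-lithio-2,2-dimethylbicyclo[3.1.0]hexane (not isolated) | CC1(C)[C@@H]2[C@@H]([C@]2([Li])Br)C[C@@H]1Br | intermediate
11 | lithium 1-[(1S,3S,5S)-3,6-endo-dibromo-2,2-dimethylbicyclo[3.1.0]hexan-6-yl]-2-chloro-1-[methoxy(methyl)amino]ethan-1-olate (not isolated) | CC1(C)[C@@H]2[C@@H]([C@]2(C(O[Li])(CCl)N(C)OC)Br)C[C@@H]1Br | intermediate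
12 | 1-[(1S,3S,5S,6S)-3,6-dibromo-2,2-dimethylbicyclo[3.1.0]hexan-6-yl]-2-chloroethan-1-one | CC1(C)[C@@H]2[C@@H]([C@]2(C(=O)CCl)Br)C[C@@H]1Br | intermediate
13 | (1S)-1-[(1S,3S,5S,6S)-3,6-dibromo-2,2-dimethylbicyclo[3.1.0]hexan-6-yl]-2-chloroethan-1-ol | CC1(C)[C@@H]2[C@@H]([C@]2([C@@H](O)CCl)Br)C[C@@H]1Br | intermediate
14 | tert-butyl{(1S)-1-[(1S,3S,5S,6S)-3,6-dibromo-2,2-dimethylbicyclo[3.1.0]hexan-6-yl]-2-chloroethoxy}dimethylsilane | CC1(C)[C@@H]2[C@@H]([C@]2([C@@H](O[Si](C)(C)C(C)(C)C)CCl)Br)C[C@@H]1Br | intermediate
15 | (5S)-5-bromo-2-[(1R)-1-(tert-butyldimethylsilyloxy)-2-chloroethyl]-4,4-dimethylcyclohex-2-en-1-ylium (not isolated) | CC1(C)C=C([C@@H](O[Si](C)(C)C(C)(C)C)CCl)[CH+]C[C@@H]1Br | intermediate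
16 | (1S,5S)-5-bromo-2-[(1R)-1-(tert-butyldimethylsilyloxy)-2-chloroethyl]-4,4-dimethylcyclohex-2-en-1-ol | O[C@H]1C[C@H](Br)C(C)(C)C=C1[C@@H](O[Si](C)(C)C(C)(C)C)CCl | intermediate
17 | acetic acid | CC(=O)O | starting material
18 | (1R,5S)-5-bromo-2-[(1R)-1-(tert-butyldimethylsilyloxy)-2-chloroethyl]-4,4-dimethylcyclohex-2-en-1-yl acetate | CC(=O)O[C@@H]1C[C@H](Br)C(C)(C)C=C1[C@@H](O[Si](C)(C)C(C)(C)C)CCl | intermediate
19 | (1R,5S)-5-bromo-2-[(1S)-1-bromo-2-chloroethyl]-4,4-dimethylcyclohex-2-en-1-yl acetate | CC(=O)O[C@@H]1C[C@H](Br)C(C)(C)C=C1[C@H](Br)CCl | target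

**Total step count:** 11. **Longest linear sequence:** 11 steps (1 → 19).

**Steps most likely to fail**

1. Step 9 (key step). Capture of the cation by water may show poor facial selectivity, because the silyloxy group of the side chain can sit on the attack face in a low-energy rotamer and so oppose the ring bromide; proton loss to a diene and slow silver-induced ionization of the ring bromide are secondary worries. The fallback makes the carbinol configuration independent of the capture. It sets out from 16, whatever its configuration at the carbinol carbon. Dess–Martin periodinane (NaHCO3, CH2Cl2) would give the enone (5S)-5-bromo-2-[(1R)-1-(tert-butyldimethylsilyloxy)-2-chloroethyl]-4,4-dimethylcyclohex-2-en-1-one F1, a β-bromo ketone that is kept away from amine bases. Luche reduction (NaBH4, CeCl3·7H2O, MeOH, −78 °C) should deliver hydride anti to the ring bromide, as with 5-substituted 2-alkylcyclohex-2-enones, giving (1R,5S)-5-bromo-2-[(1R)-1-(tert-butyldimethylsilyloxy)-2-chloroethyl]-4,4-dimethylcyclohex-2-en-1-ol F2. Acetylation (Ac2O, pyridine, DMAP) returns to the route at 18.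

2. Step 2. Substitution at the carbinol next to the quaternary carbon may be overtaken by elimination or by ionization with a 1,2-shift, with loss of material or of configuration. The fallback makes the carbinol allylic before the displacement and sets out from 1. IBX (DMSO, 70 °C) would dehydrogenate 1 to 2,2-dimethylcyclopent-4-ene-1,3-dione F3. CBS reduction with the same (S)-catalyst would reduce one of the two equivalent enone carbonyls to (4R)-4-hydroxy-5,5-dimethylcyclopent-2-en-1-one F4. Ionization of this allylic carbinol would give a destabilized 4-oxocyclopentenyl cation, so Appel bromination (CBr4, PPh3, CH2Cl2, 0 °C) should proceed by clean SN2 inversion to (4S)-4-bromo-5,5-dimethylcyclopent-2-en-1-one F5. Diimide (dipotassium azodicarboxylate, AcOH, MeOH) would saturate the enone double bond without touching the C–Br bond and rejoin the route at 4.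

3. Step 6. The kinetically formed exo-lithio carbenoid may equilibrate to the endo-lithio isomer or undergo α-elimination before acylation; an exo bromide cannot ionize in step 9. The fallback avoids the carbenoid and attaches the side chain after ring expansion; it sets out from 8 and rejoins at 19. The AgNO3/CaCO3 ring expansion applied to 8 (the exo bromine remains as a vinyl bromide) would give (1S,5S)-2,5-dibromo-4,4-dimethylcyclohex-2-en-1-ol F6. Mitsunobu inversion with acetic acid would give (1R,5S)-2,5-dibromo-4,4-dimethylcyclohex-2-en-1-yl acetate F7. Stille coupling with tributyl(1-ethoxyvinyl)stannane (PdCl2(PPh3)2, CuI, DMF) would give (1R,5S)-5-bromo-2-(1-ethoxyethenyl)-4,4-dimethylcyclohex-2-en-1-yl acetate F8. NCS in aqueous THF would convert the enol ether into (1R,5S)-5-bromo-2-(2-chloroacetyl)-4,4-dimethylcyclohex-2-en-1-yl acetate F9. CBS reduction with the (R)-catalyst and catecholborane would give (1R,5S)-5-bromo-2-[(1R)-2-chloro-1-hydroxyethyl]-4,4-dimethylcyclohex-2-en-1-yl acetate F10. Appel bromination (CBr4, PPh3) with inversion would give 19.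

**Further compounds**
F1 | step 9 | (5S)-5-bromo-2-[(1R)-1-(tert-butyldimethylsilyloxy)-2-chloroethyl]-4,4-dimethylcyclohex-2-en-1-one | O=C1C[C@H](Br)C(C)(C)C=C1[C@@H](O[Si](C)(C)C(C)(C)C)CCl
F2 | step 9 | (1R,5S)-5-bromo-2-[(1R)-1-(tert-butyldimethylsilyloxy)-2-chloroethyl]-4,4-dimethylcyclohex-2-en-1-ol | O[C@@H]1C[C@H](Br)C(C)(C)C=C1[C@@H](O[Si](C)(C)C(C)(C)C)CCl
F3 | step 2 | 2,2-dimethylcyclopent-4-ene-1,3-dione | CC1(C)C(=O)C=CC1=O
F4 | step 2 | (4R)-4-hydroxy-5,5-dimethylcyclopent-2-en-1-one | CC1(C)C(=O)C=C[C@H]1O
F5 | step 2 | (4S)-4-bromo-5,5-dimethylcyclopent-2-en-1-one | CC1(C)C(=O)C=C[C@@H]1Br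
F6 | step 6 | (1S,5S)-2,5-dibromo-4,4-dimethylcyclohex-2-en-1-ol | O[C@H]1C[C@H](Br)C(C)(C)C=C1Br
F7 | step 6 | (1R,5S)-2,5-dibromo-4,4-dimethylcyclohex-2-en-1-yl acetate | CC(=O)O[C@@H]1C[C@H](Br)C(C)(C)C=C1Br
F8 | step 6 | (1R,5S)-5-bromo-2-(1-ethoxyethenyl)-4,4-dimethylcyclohex-2-en-1-yl acetate | CC(=O)O[C@@H]1C[C@H](Br)C(C)(C)C=C1C(=C)OCC
F9 | step 6 | (1R,5S)-5-bromo-2-(2-chloroacetyl)-4,4-dimethylcyclohex-2-en-1-yl acetate | CC(=O)O[C@@H]1C[C@H](Br)C(C)(C)C=C1C(=O)CCl
F10 | step 6 | (1R,5S)-5-bromo-2-[(1R)-2-chloro-1-hydroxyethyl]-4,4-dimethylcyclohex-2-en-1-yl acetate | CC(=O)O[C@@H]1C[C@H](Br)C(C)(C)C=C1[C@@H](O)CCl
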